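**Retrosynthetic overview**

1. Target 12 ⇐ octamethyl ether 11 (global O-demethylation) ⇐ 3-methyl bis-enone 9 + aldehyde 10 (vinylogous aldol condensation adds the styryl arm last).
2. 9 ⇐ alkynyl methoxymalonate 6 + boronic acid 7 in one flask: Ni-catalysed anti-arylative acylation of one ester (C5–C6 bond, ring B, fixes C6a), then vinylogous Dieckmann closure onto the other ester (C1–C2 bond, ring A; C3a follows as the cis ring fusion).
3. 6 ⇐ tartronate 5 (O-methylation) ⇐ enyne 3 + diethyl ketomalonate 4 (carbonyl-ene makes the C3a–C6a bond and the isopropenyl arm) ⇐ 1 + 2 (Sonogashira).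
4. Ring order: the three aryl rings are bought; ring B, then ring A, both in step 4.

Assumption: atom labels C1–C6a are the pentalene locants of the target, and the t-Bu-PHOX enantiomer is chosen to give the (6aS) series.

**Route**

Step 1
Reactants: 1 5-ethynyl-1,2,3-trimethoxybenzene; 2 1-bromo-2-methylprop-1-ene
Product: 3 1,2,3-trimethoxy-5-(4-methylpent-3-en-1-yn-1-yl)benzene
Conditions: PdCl2(PPh3)2 (2 mol%), CuI (4 mol%), Et3N, THF, 50 °C
Reagents that add atoms: none
Why: Sonogashira coupling of a terminal aryl alkyne with an unhindered vinyl bromide is reliable, and because the alkene terminus carries two identical methyl groups there is no alkene geometry or stereocentre to control.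

Step 2
Reactants: 3 1,2,3-trimethoxy-5-(4-methylpent-3-en-1-yn-1-yl)benzene; 4 diethyl 2-oxopropanedioate
Product: 5 diethyl 2-hydroxy-2-[2-methyl-5-(3,4,5-trimethoxyphenyl)pent-1-en-4-yn-3-yl]propanedioate (racemic)
Conditions: PhMe, 120 °C, sealed tube
Reagents that add atoms: none
Why: Thermal carbonyl-ene reaction, in which the very electrophilic ketone of 4 bonds to the less substituted alkene carbon of 3 while a methyl hydrogen moves to oxygen (the only ene pathway available, since the alkyne side has no allylic hydrogen); the new C3a stereocentre forms as a racemate and is erased again in step 4.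

Step 3
Reactants: 5 diethyl 2-hydroxy-2-[2-methyl-5-(3,4,5-trimethoxyphenyl)pent-1-en-4-yn-3-yl]propanedioate
Product: 6 diethyl 2-methoxy-2-[2-methyl-5-(3,4,5-trimethoxyphenyl)pent-1-en-4-yn-3-yl]propanedioate (racemic)
Conditions: NaH, MeI, DMF, 0 °C → rt
Reagents that add atoms: iodomethane (CI)
Why: Williamson etherification of the tartronate alkoxide, the only acidic site, caps the tertiary alcohol so that no alkoxide can trigger retro-aldol cleavage of the C3a–C6a bond (and hence racemisation) in the basic steps 4 and 5; no stereocentre is touched.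

Step 4
Reactants: 6 diethyl 2-methoxy-2-[2-methyl-5-(3,4,5-trimethoxyphenyl)pent-1-en-4-yn-3-yl]propanedioate; 7 (3,5-dimethoxyphenyl)boronic acid
Product: 9 (3aS,6aS)-4-(3,5-dimethoxyphenyl)-6a-methoxy-3-methyl-5-(3,4,5-trimethoxyphenyl)-3a,6a-dihydropentalene-1,6-dione, via cyclopentenone ester 8 (not isolated)
Conditions: 7 (2 equiv), Ni(OAc)2·4H2O (10 mol%), t-Bu-PHOX (12 mol%, enantiomer giving 6aS in 9), CF3CH2OH, 80 °C; evaporate; LiN(SiMe3)2 (5 equiv), THF, −78 → 0 °C; AcOH; then Et3N (cat.), CH2Cl2, rt
Reagents that add atoms: none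
Why: Proposed new method: the Ar–Ni intermediate from 7 adds syn across the aryl alkyne of 6 with the metal on the carbon bearing the trimethoxyphenyl group, the alkenyl–Ni intermediate undergoes reversible E/Z isomerisation and acylates one of the two ester groups chosen by the chiral phosphinooxazoline ligand (closest known reaction: nickel-catalysed desymmetrising anti-carbometallative arylative cyclisation of alkynyl malonates to cyclopent-2-enones), which closes ring B and fixes C6a in 8; the C3a–H of 8 is now doubly allylic and γ to the enone, so LiN(SiMe3)2 forms a trienolate that erases the racemic C3a centre and attacks the remaining ester through its terminal CH2 (vinylogous Dieckmann condensation, 5-exo-trig) to close ring A, and equilibrating protonation can only give the cis-fused bis-enone, so C3a follows from C6a.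

Step 5
Reactants: 9 (3aS,6aS)-4-(3,5-dimethoxyphenyl)-6a-methoxy-3-methyl-5-(3,4,5-trimethoxyphenyl)-3a,6a-dihydropentalene-1,6-dione; 10 3,5-dimethoxybenzaldehyde
Product: 11 (3aS,6aS)-4-(3,5-dimethoxyphenyl)-3-[(E)-2-(3,5-dimethoxyphenyl)ethenyl]-6a-methoxy-5-(3,4,5-trimethoxyphenyl)-3a,6a-dihydropentalene-1,6-dione
Conditions: NaOMe (2 equiv), MeOH–THF, 40 °C; AcOH
Reagents that add atoms: none
Why: Vinylogous aldol condensation (as in the styryl condensations of isophorone): C6a is quaternary so there is no α′-hydrogen, reversible adducts at C2, C3a or C5 have no comparably stable dehydration product, and only the 3-methyl group condenses irreversibly to the conjugated (E)-styryl dienone; C6a cannot racemise because the methyl ether blocks retro-aldol, and C3a can only be reprotonated cis to the C6a–O bond.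

Step 6
Reactants: 11 (3aS,6aS)-4-(3,5-dimethoxyphenyl)-3-[(E)-2-(3,5-dimethoxyphenyl)ethenyl]-6a-methoxy-5-(3,4,5-trimethoxyphenyl)-3a,6a-dihydropentalene-1,6-dione
Product: 12 (3aS,6aS)-4-(3,5-dihydroxyphenyl)-3-[(E)-2-(3,5-dihydroxyphenyl)ethenyl]-6a-hydroxy-5-(3,4,5-trihydroxyphenyl)-3a,6a-dihydropentalene-1,6-dione
Conditions: BBr3 (20 equiv), CH2Cl2, −78 → 0 °C; MeOH, then H2O (argon)
Reagents that add atoms: none
Why: Exhaustive BBr3 ether cleavage, in which every O–CH3 is cleaved by bromide attack at methyl after boron coordination; the tertiary methyl ether reacts the same way because chelation to the flanking ketones helps and its tertiary cation is disfavoured by two acyl groups, so neither stereocentre is touched under these acidic conditions.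

**Compound list**

1 | 5-ethynyl-1,2,3-trimethoxybenzene | C#Cc1cc(OC)c(OC)c(OC)c1 | starting material
2 | 1-bromo-2-methylprop-1-ene | CC(C)=CBr | starting material
3 | 1,2,3-trimethoxy-5-(4-methylpent-3-en-1-yn-1-yl)benzene | CC(C)=CC#Cc1cc(OC)c(OC)c(OC)c1 | intermediate
4 | diethyl 2-oxopropanedioate (diethyl ketomalonate) | CCOC(=O)C(=O)C(=O)OCC | starting material
5 | diethyl 2-hydroxy-2-[2-methyl-5-(3,4,5-trimethoxyphenyl)pent-1-en-4-yn-3-yl]propanedioate (racemic) | CCOC(=O)C(O)(C(=O)OCC)C(C(C)=C)C#Cc1cc(OC)c(OC)c(OC)c1 | intermediate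
6 | diethyl 2-methoxy-2-[2-methyl-5-(3,4,5-trimethoxyphenyl)pent-1-en-4-yn-3-yl]propanedioate (racemic) | CCOC(=O)C(OC)(C(=O)OCC)C(C(C)=C)C#Cc1cc(OC)c(OC)c(OC)c1 | intermediate
7 | (3,5-dimethoxyphenyl)boronic acid | COc1cc(OC)cc(B(O)O)c1 | starting material
8 | ethyl (1R)-4-(3,5-dimethoxyphenyl)-1-methoxy-2-oxo-5-(prop-1-en-2-yl)-3-(3,4,5-trimethoxyphenyl)cyclopent-3-ene-1-carboxylate (both C5 epimers) | CCOC(=O)[C@]1(OC)C(=O)C(c2cc(OC)c(OC)c(OC)c2)=C(c2cc(OC)cc(OC)c2)C1C(C)=C | intermediate (not isolated)
9 | (3aS,6aS)-4-(3,5-dimethoxyphenyl)-6a-methoxy-3-methyl-5-(3,4,5-trimethoxyphenyl)-3a,6a-dihydropentalene-1,6-dione | O=C1C=C(C)[C@H]2C(c3cc(OC)cc(OC)c3)=C(c3cc(OC)c(OC)c(OC)c3)C(=O)[C@@]12OC | intermediate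
10 | 3,5-dimethoxybenzaldehyde | O=Cc1cc(OC)cc(OC)c1 | starting material
11 | (3aS,6aS)-4-(3,5-dimethoxyphenyl)-3-[(E)-2-(3,5-dimethoxyphenyl)ethenyl]-6a-methoxy-5-(3,4,5-trimethoxyphenyl)-3a,6a-dihydropentalene-1,6-dione | O=C1C=C(/C=C/c2cc(OC)cc(OC)c2)[C@H]2C(c3cc(OC)cc(OC)c3)=C(c3cc(OC)c(OC)c(OC)c3)C(=O)[C@@]12OC | intermediate
12 | (3aS,6aS)-4-(3,5-dihydroxyphenyl)-3-[(E)-2-(3,5-dihydroxyphenyl)ethenyl]-6a-hydroxy-5-(3,4,5-trihydroxyphenyl)-3a,6a-dihydropentalene-1,6-dione | O=C1C=C(/C=C/c2cc(O)cc(O)c2)[C@H]2C(c3cc(O)cc(O)c3)=C(c3cc(O)c(O)c(O)c3)C(=O)[C@@]12O | target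

**Step count**

Total steps: 6. Longest linear sequence: 6 (1 → 3 → 5 → 6 → 9 → 11 → 12).

**Three steps most likely to fail**

Step 4 (most at risk). The aryl group has to be delivered to an alkyne carbon next to a branched carbon, which may slow the addition or erode its regiochemistry. Because C3a of 6 is racemic, the two enantiomers of 6 are a matched and a mismatched partner for the chiral catalyst, so the ee of 9 may be lower than in the parent reaction. The Dieckmann closure through a trienolate terminus is also untested.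

The fallback sets out from compound 1 and comes back to the route at compound 9. Alkyne 1 is lithiated (n-BuLi) and treated with paraformaldehyde to give 3-(3,4,5-trimethoxyphenyl)prop-2-yn-1-ol F1, which is converted (MsCl, Et3N) into 3-(3,4,5-trimethoxyphenyl)prop-2-yn-1-yl methanesulfonate F2. Alkylation of the sodium salt of commercial dimethyl 2-methoxypropanedioate gives dimethyl 2-methoxy-2-[3-(3,4,5-trimethoxyphenyl)prop-2-yn-1-yl]propanedioate F3, which has no propargylic branch or stereocentre and is exactly the substrate type of the known desymmetrisation. Cyclisation with 7 under the Ni(OAc)2·4H2O/t-Bu-PHOX conditions, where the ligand enantiomer is chosen for the required configuration, gives methyl (1R)-4-(3,5-dimethoxyphenyl)-1-methoxy-2-oxo-3-(3,4,5-trimethoxyphenyl)cyclopent-3-ene-1-carboxylate F4, which is isolated and its ee checked. Its vinylogous CH2 is condensed with acetone (pyrrolidine, MeOH, fulvene-type condensation) to methyl (1R)-4-(3,5-dimethoxyphenyl)-1-methoxy-2-oxo-5-(propan-2-ylidene)-3-(3,4,5-trimethoxyphenyl)cyclopent-3-ene-1-carboxylate F5, and LiN(SiMe3)2 then closes ring A by the same vinylogous Dieckmann reaction to give 9. This costs three more steps.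

Step 5. The substrate rests as a delocalised anion whose nucleophilic carbons are C2, C3a and C5, not the methyl carbon, so a 2-benzylidene isomer could compete, and methoxide could open the non-enolisable 1,3-diketone by retro-Claisen attack.

The fallback sets out from compound 9 and comes back at compound 11. Compound 9 is treated with 2.2 equiv LiN(i-Pr)2 at −78 °C to form the dianion (C3a–H first, then the methyl group), whose last-formed and more reactive methyl-derived carbon adds irreversibly to 10. The product, (3aS,6aS)-4-(3,5-dimethoxyphenyl)-3-[2-(3,5-dimethoxyphenyl)-2-hydroxyethyl]-6a-methoxy-5-(3,4,5-trimethoxyphenyl)-3a,6a-dihydropentalene-1,6-dione F6 (carbinol epimers), is dehydrated in a separate acid-catalysed step (TsOH cat., PhMe, 60 °C) to 11. This replaces the thermodynamic one-pot condensation by a kinetic dianion aldol with a separate elimination.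

Step 6. Eight ether cleavages are asked of a polyphenolic styryl dienone that is sensitive to acid and air, and the hindered tertiary methyl ether may lag behind.

The fallback sets out from compound 9 and comes back at compound 12. Compound 9, which has no styryl dienone yet, is demethylated first (BBr3, CH2Cl2, if necessary with warming) to (3aS,6aS)-4-(3,5-dihydroxyphenyl)-6a-hydroxy-3-methyl-5-(3,4,5-trihydroxyphenyl)-3a,6a-dihydropentalene-1,6-dione F7. The styryl arm is then added last by vinylogous condensation with commercial 3,5-dihydroxybenzaldehyde under buffered amine catalysis (pyrrolidinium acetate, EtOH, 50 °C), conditions in which the tertiary alcohol is never an alkoxide, to give 12 directly.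

**Further compounds**

F1 | step 4 | 3-(3,4,5-trimethoxyphenyl)prop-2-yn-1-ol | OCC#Cc1cc(OC)c(OC)c(OC)c1
F2 | step 4 | 3-(3,4,5-trimethoxyphenyl)prop-2-yn-1-yl methanesulfonate | CS(=O)(=O)OCC#Cc1cc(OC)c(OC)c(OC)c1
F3 | step 4 | dimethyl 2-methoxy-2-[3-(3,4,5-trimethoxyphenyl)prop-2-yn-1-yl]propanedioate | COC(=O)C(OC)(CC#Cc1cc(OC)c(OC)c(OC)c1)C(=O)OC
F4 | step 4 | methyl (1R)-4-(3,5-dimethoxyphenyl)-1-methoxy-2-oxo-3-(3,4,5-trimethoxyphenyl)cyclopent-3-ene-1-carboxylate | COC(=O)[C@]1(OC)C(=O)C(c2cc(OC)c(OC)c(OC)c2)=C(c2cc(OC)cc(OC)c2)C1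
F5 | step 4 | methyl (1R)-4-(3,5-dimethoxyphenyl)-1-methoxy-2-oxo-5-(propan-2-ylidene)-3-(3,4,5-trimethoxyphenyl)cyclopent-3-ene-1-carboxylate | COC(=O)[C@]1(OC)C(=O)C(c2cc(OC)c(OC)c(OC)c2)=C(c2cc(OC)cc(OC)c2)C1=C(C)C
F6 | step 5 | (3aS,6aS)-4-(3,5-dimethoxyphenyl)-3-[2-(3,5-dimethoxyphenyl)-2-hydroxyethyl]-6a-methoxy-5-(3,4,5-trimethoxyphenyl)-3a,6a-dihydropentalene-1,6-dione (carbinol epimers) | O=C1C=C(CC(O)c2cc(OC)cc(OC)c2)[C@H]2C(c3cc(OC)cc(OC)c3)=C(c3cc(OC)c(OC)c(OC)c3)C(=O)[C@@]12OC
F7 | step 6 | (3aS,6aS)-4-(3,5-dihydroxyphenyl)-6a-hydroxy-3-methyl-5-(3,4,5-trihydroxyphenyl)-3a,6a-dihydropentalene-1,6-dione | O=C1C=C(C)[C@H]2C(c3cc(O)cc(O)c3)=C(c3cc(O)c(O)c(O)c3)C(=O)[C@@]12O
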